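The target is cut at the σ-bond between the vinylic carbon of its 1,1-disubstituted alkene (the carbon on C4 of bromohydrin ring B) and the allylic methylene on C3 of epoxide ring A. This sp2–sp3 bond lies outside both rings and touches none of the seven stereocentres, so it can be made last. A B-alkyl Suzuki–Miyaura coupling joins a ring A iodomethyl epoxide, made from (S)-carvone and converted in the flask into a 9-BBN borinate, to a ring B 1-iodovinyl cis-bromohydrin made from (1S,2S,4R)-limonene-1,2-diol. One operation delivers the complete unprotected target, each half arriving with its stereochemistry finished.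

Key step: step 11

Assumption: (S)-(+)-carvone and (1S,2S,4R)-(+)-limonene-1,2-diol are taken as commercial; within each ring the p-menthane locants are used (C1 carries the methyl group, C4 the three-carbon branch), and compounds 1–4 keep carvone locants (carvone C6 becomes C3 of ring A).
Remark: the hydrazone geometries, the sulfur configuration of 12, the ozonide carbon of 10 and the nitrogen-bearing carbon of 5 have no stereochemical consequence.

Step 1
Reactants: 1 (S)-(+)-carvone
Product: 3 (5S,6S)-6-(hydroxymethyl)-2-methyl-5-(prop-1-en-2-yl)cyclohex-2-en-1-one, via lithium dienolate 2 (not isolated)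
Conditions: LiN(iPr)2, THF, −78 °C; CH2O (monomeric gas from cracked paraformaldehyde), −78 → −40 °C; aq NH4Cl
Reagents that add atoms: formaldehyde C=O
Why: Kinetic deprotonation at C6 gives the cross-conjugated lithium dienolate 2, and its aldol addition to formaldehyde should occur on the face anti to the C5 isopropenyl group, setting C6 trans (substrate control, and also the thermodynamically preferred diequatorial isomer).

Step 2
Reactants: 3 (5S,6S)-6-(hydroxymethyl)carvone
Product: 4 tosylhydrazone of 3
Conditions: TsNHNH2, MeOH, PPTS (cat.), 20 °C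
Reagents that add atoms: 4-methylbenzenesulfonohydrazide Cc1ccc(cc1)S(=O)(=O)NN
Why: Hydrazone formation by condensation of the ketone with tosylhydrazide under near-neutral conditions, which should leave the enolisable C6 centre and the β-hydroxy ketone unchanged.

Step 3
Reactants: 4 tosylhydrazone
Product: 6 [(1S,6S)-3-methyl-6-(prop-1-en-2-yl)cyclohex-2-en-1-yl]methanol, via allylic diazene 5 (not isolated)
Conditions: catecholborane, CHCl3, 0 °C; then NaOAc·3H2O, reflux
Reagents that add atoms: none
Why: Reductive 1,3-transposition of an enone tosylhydrazone: hydride adds to C=N, acetate-induced loss of sulfinate gives diazene 5, and its retro-ene loss of N2 places the double bond at the former carbonyl carbon (C1=C2 of ring A) while both stereocentres stay untouched.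

Step 4
Reactants: 6 homoallylic alcohol
Product: 7 [(1R,2S,3S,6S)-6-methyl-3-(prop-1-en-2-yl)-7-oxabicyclo[4.1.0]heptan-2-yl]methanol
Conditions: VO(acac)2 (cat.), t-BuOOH (in decane), CH2Cl2, 0 → 20 °C
Reagents that add atoms: tert-butyl hydroperoxide CC(C)(C)OO
Why: Hydroxyl-directed vanadium-catalysed epoxidation of a homoallylic alcohol: the vanadium-bound alkoxide should deliver oxygen to the trisubstituted ring alkene on the face carrying the CH2OH group (syn to the C3 substituent, anti to isopropenyl), leaving the undirected and less electron-rich isopropenyl group.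

Step 5
Reactants: 7 epoxy alcohol
Product: 8 (1R,2R,3S,6S)-2-(iodomethyl)-6-methyl-3-(prop-1-en-2-yl)-7-oxabicyclo[4.1.0]heptane
Conditions: PPh3, I2, imidazole, CH2Cl2, 0 → 20 °C
Reagents that add atoms: iodine II
Why: Appel-type iodination of the primary alcohol with imidazole as buffer, conditions that trisubstituted epoxides usually tolerate; no stereocentre is touched.

Step 6
Reactants: 9 (1S,2S,4R)-limonene-1,2-diol
Product: 11 1-[(1R,3S,4S)-3,4-dihydroxy-4-methylcyclohexyl]ethan-1-one, via ozonide 10 (not isolated)
Conditions: O3, CH2Cl2, −78 °C; then Me2S, −78 → 20 °C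
Reagents that add atoms: ozone [O-][O+]=O
Why: Ozonolysis of the isopropenyl group, the only alkene, with reductive cleavage of ozonide 10 should give the methyl ketone without affecting the diol or the three stereocentres.

Step 7
Reactants: 11 keto diol
Product: 13 (3aS,5R,7aS)-5-acetyl-7a-methylhexahydro-1,3,2-benzodioxathiole 2,2-dioxide (trans-fused cyclic sulfate), via cyclic sulfite 12 (not isolated)
Conditions: SOCl2, Et3N, CH2Cl2, 0 °C; then RuCl3 hydrate (cat.), NaIO4, MeCN/H2O, 0 °C
Reagents that add atoms: thionyl chloride O=S(Cl)Cl; sodium periodate [Na+].[O-]I(=O)(=O)=O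
Why: Two-stage cyclic sulfate synthesis (cyclic sulfite, then RuCl3/NaIO4 oxidation at sulfur): the trans-diol closes the five-membered ring from its diequatorial chair and no stereocentre changes.

Step 8
Reactants: 13 cyclic sulfate
Product: 15 1-[(1R,3R,4S)-3-bromo-4-hydroxy-4-methylcyclohexyl]ethan-1-one, via lithium bromo sulfate 14 (not isolated)
Conditions: LiBr, THF, 20 → 50 °C; then H2SO4 (cat.), H2O (2 equiv), THF, 20 °C
Reagents that add atoms: lithium bromide [Li+].[Br-]
Why: Nucleophilic opening of a cyclic sulfate: bromide attacks the secondary carbon by SN2 with inversion (bromine ends cis to the tertiary oxygen), the tied-back sulfate excluding epoxide formation and oxygen participation, and acid-catalysed sulfur–oxygen hydrolysis of monoester 14 then frees the tertiary alcohol with retention.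

Step 9
Reactants: 15 keto bromohydrin
Product: 16 (1S,2R,4R)-2-bromo-4-(1-hydrazinylideneethyl)-1-methylcyclohexan-1-ol
Conditions: N2H4·H2O (excess), Et3N, EtOH, 50 °C
Reagents that add atoms: hydrazine hydrate NN.O
Why: Hydrazone formation from the methyl ketone with excess hydrazine (suppresses the azine); the cis-bromohydrin has no anti oxygen–bromine arrangement and so cannot close to an epoxide under the mild base.

Step 10
Reactants: 16 hydrazone
Product: 18 (1S,2R,4R)-2-bromo-4-(1-iodoethenyl)-1-methylcyclohexan-1-ol, via diazoalkane 17 (not isolated)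
Conditions: I2, 1,1,3,3-tetramethylguanidine, THF, 0 → 20 °C
Reagents that add atoms: iodine II
Why: Barton hydrazone iodination: iodine oxidises the hydrazone to diazoalkane 17, and iodination with loss of N2 followed by guanidine-mediated proton loss from the methyl group should give the less substituted 1-iodovinyl group, the ring stereocentres being remote from the reacting carbon.

Step 11
Reactants: 8 ring A iodide (1.5 equiv); 18 ring B vinyl iodide
Product: 21 (1S,2R,4R)-2-bromo-1-methyl-4-{3-[(1R,2R,3S,6S)-6-methyl-3-(prop-1-en-2-yl)-7-oxabicyclo[4.1.0]heptan-2-yl]prop-1-en-2-yl}cyclohexan-1-ol, via alkyllithium 19 (not isolated), via lithium borinate 20 (not isolated)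
Conditions: 8, t-BuLi (2 equiv per 8), Et2O, −78 °C; B-methoxy-9-BBN, THF, −78 → 20 °C; then 18, Pd(dppf)Cl2 (cat.), AsPh3, aq K3PO4, DMF, 20 °C
Reagents that add atoms: none
Why: Iodine–lithium exchange on 8 gives primary alkyllithium 19, which B-methoxy-9-BBN captures as borinate 20; zerovalent palladium then inserts into the vinyl carbon–iodine bond of 18, the primary alkyl group passes from boron to palladium, and reductive elimination forms the C(sp2)–C(sp3) bond. The closest known reaction type is the B-alkyl Suzuki–Miyaura coupling in its lithium alkyl(methoxy)borinate variant. No ring is closed and no stereocentre is formed; all seven stereocentres are carried in unchanged because the new bond lies one atom away from C3 of ring A and from C4 of ring B. The step needs chemoselectivity: the vinyl iodide must react and the secondary carbon–bromine bond must not (oxidative addition at the sp2 iodide is far faster, and Pd(dppf)Cl2 leaves unactivated secondary alkyl bromides alone at 20 °C), 19 must not open the epoxide (its CH2Li group is cis to the epoxide oxygen, so no backside closure is possible at −78 °C), and β-hydride loss from the alkylpalladium should be outrun by reductive elimination from the wide-bite-angle dppf complex. The cis-bromohydrin cannot close to an epoxide under the phosphate base because bromine and oxygen are not anti, and the free tertiary alcohol is tolerated by the borinate.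

Compound list
1 | (S)-(+)-carvone, (5S)-2-methyl-5-(prop-1-en-2-yl)cyclohex-2-en-1-one | CC1=CC[C@@H](CC1=O)C(C)=C | starting material
2 | lithium dienolate of 1 (C1–O–Li, C1=C6 and C2=C3) | [Li]OC1=C[C@@H](C(C)=C)CC=C1C | intermediate (not isolated)
3 | (5S,6S)-6-(hydroxymethyl)-2-methyl-5-(prop-1-en-2-yl)cyclohex-2-en-1-one (CH2OH trans to isopropenyl) | OC[C@@H]1[C@@H](C(=C)C)CC=C(C)C1=O | intermediate
4 | N'-[(5S,6R)-6-(hydroxymethyl)-2-methyl-5-(prop-1-en-2-yl)cyclohex-2-en-1-ylidene]-4-methylbenzenesulfonohydrazide (same spatial arrangement as 3) | OC[C@@H]1[C@@H](C(=C)C)CC=C(C)C1=NNS(=O)(=O)c2ccc(C)cc2 | intermediate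
5 | allylic diazene: 4 with C=N–NHTs reduced to CH–N=NH, nitrogen drawn cis to CH2OH | OC[C@@H]1[C@@H](C(=C)C)CC=C(C)[C@@H]1N=N | intermediate (not isolated)
6 | [(1S,6S)-3-methyl-6-(prop-1-en-2-yl)cyclohex-2-en-1-yl]methanol (CH2OH trans to isopropenyl) | OC[C@@H]1[C@@H](C(=C)C)CCC(C)=C1 | intermediate
7 | [(1R,2S,3S,6S)-6-methyl-3-(prop-1-en-2-yl)-7-oxabicyclo[4.1.0]heptan-2-yl]methanol (epoxide oxygen cis to CH2OH, trans to isopropenyl) | OC[C@@H]1[C@@H](C(=C)C)CC[C@]2(C)O[C@H]12 | intermediate
8 | (1R,2R,3S,6S)-2-(iodomethyl)-6-methyl-3-(prop-1-en-2-yl)-7-oxabicyclo[4.1.0]heptane | IC[C@@H]1[C@@H](C(=C)C)CC[C@]2(C)O[C@H]12 | intermediate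
9 | (1S,2S,4R)-limonene-1,2-diol, (1S,2S,4R)-1-methyl-4-(prop-1-en-2-yl)cyclohexane-1,2-diol | CC(=C)[C@@H]1CC[C@](C)(O)[C@@H](O)C1 | starting material
10 | ozonide: (1S,2S,4R)-1-methyl-4-(3-methyl-1,2,4-trioxolan-3-yl)cyclohexane-1,2-diol (epimers at the trioxolane carbon) | CC2(OCOO2)[C@@H]1CC[C@](C)(O)[C@@H](O)C1 | intermediate (not isolated)
11 | 1-[(1R,3S,4S)-3,4-dihydroxy-4-methylcyclohexyl]ethan-1-one | CC(=O)[C@@H]1CC[C@](C)(O)[C@@H](O)C1 | intermediate
12 | trans-fused cyclic sulfite of 11 (epimers at sulfur) | CC(=O)[C@@H]1CC[C@]2(C)OS(=O)O[C@H]2C1 | intermediate (not isolated)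
13 | (3aS,5R,7aS)-5-acetyl-7a-methylhexahydro-1,3,2-benzodioxathiole 2,2-dioxide (trans-fused cyclic sulfate of 11) | CC(=O)[C@@H]1CC[C@]2(C)OS(=O)(=O)O[C@H]2C1 | intermediate
14 | lithium (1S,2R,4R)-4-acetyl-2-bromo-1-methylcyclohexyl sulfate | CC(=O)[C@@H]1CC[C@](C)(OS(=O)(=O)[O-])[C@H](Br)C1.[Li+] | intermediate (not isolated)
15 | 1-[(1R,3R,4S)-3-bromo-4-hydroxy-4-methylcyclohexyl]ethan-1-one (OH, Br and acetyl all cis) | CC(=O)[C@@H]1CC[C@](C)(O)[C@H](Br)C1 | intermediate
16 | (1S,2R,4R)-2-bromo-4-(1-hydrazinylideneethyl)-1-methylcyclohexan-1-ol | CC(=NN)[C@@H]1CC[C@](C)(O)[C@H](Br)C1 | intermediate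
17 | (1S,2R,4R)-2-bromo-4-(1-diazoethyl)-1-methylcyclohexan-1-ol | CC(=[N+]=[N-])[C@@H]1CC[C@](C)(O)[C@H](Br)C1 | intermediate (not isolated)
18 | (1S,2R,4R)-2-bromo-4-(1-iodoethenyl)-1-methylcyclohexan-1-ol | C=C(I)[C@@H]1CC[C@](C)(O)[C@H](Br)C1 | intermediate
19 | alkyllithium from 8 (CH2Li in place of CH2I) | [Li]C[C@@H]1[C@@H](C(=C)C)CC[C@]2(C)O[C@H]12 | intermediate (not isolated)
20 | lithium B-methoxy-B-alkyl-9-borabicyclo[3.3.1]nonane borinate (alkyl = the ring A methylene of 19) | CO[B-]1(C[C@@H]2[C@@H](C(=C)C)CC[C@]3(C)O[C@H]23)C4CCCC1CCC4.[Li+] | intermediate (not isolated)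
21 | (1S,2R,4R)-2-bromo-1-methyl-4-{3-[(1R,2R,3S,6S)-6-methyl-3-(prop-1-en-2-yl)-7-oxabicyclo[4.1.0]heptan-2-yl]prop-1-en-2-yl}cyclohexan-1-ol | C=C(C[C@@H]1[C@@H](C(=C)C)CC[C@]2(C)O[C@H]12)[C@@H]1CC[C@](C)(O)[C@H](Br)C1 | target

Total step count: 11 (steps 1–5 to iodide 8, steps 6–10 to vinyl iodide 18, step 11 the union).
Longest linear sequence: 6 steps (1–5 then 11, or 6–10 then 11).

Steps most likely to fail

1. Step 8. The bromide attack on the trans-fused cyclic sulfate may be too slow, because the attacked carbon adjoins the quaternary centre and the reacting conformer holds the acetyl group axial on the attacked face, so elimination could take over. The hydrolysis of the tertiary sulfate could also drift to carbon–oxygen ionisation and lose the C1 configuration. The fallback sets out from keto diol 11 and uses an open-chain sulfonate in the normal chair, where bromide attacks equatorially. Both hydroxyls are silylated with N-(trimethylsilyl)imidazole to give the bis(trimethylsilyl) ether F1. The secondary silyl ether is removed selectively (K2CO3, MeOH, 0 °C) to give the tertiary silyl ether F2. Triflation (Tf2O, pyridine, CH2Cl2, −20 °C) gives the secondary triflate F3, and Bu4NBr in toluene at 20 °C displaces it with inversion to give the silylated cis-bromide F4. Citric acid in MeOH removes the silyl group and the route is rejoined at 15.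

2. Step 10. The iodinated cationic intermediate may be captured by the cis tertiary hydroxyl across the ring (bridged ether formation), over-iodination may give the geminal diiodide, or proton loss toward the ring may give the internal vinyl iodide. The fallback sets out from 15 and replaces the vinyl iodide by an enol triflate. Silylation with N-(trimethylsilyl)imidazole gives F4, the silyl ether described under the step 8 fallback. Kinetic deprotonation at the methyl group with KN(SiMe3)2 (THF, −78 °C) and trapping with PhNTf2 give the vinyl triflate F5. F5 is coupled with borinate 20 under the step 11 conditions to give the silyl ether of the target F6, and K2CO3 in MeOH rejoins the route at 21.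

3. Step 11. The iodine–lithium exchange may be incomplete or the organolithium protonated, and the β-branched alkyl group may leave boron slowly, so that protodeboronation and reduction of the vinyl iodide compete. The fallback sets out from 8 and changes the union to a Negishi coupling. Exchange with t-BuLi followed by ZnCl2 (1 equiv, −78 → 0 °C) gives the alkylzinc chloride F7. F7 is coupled with 18 using Pd(PPh3)4 (zerovalent palladium) in THF at 20 °C without aqueous base, and the route is rejoined directly at 21.

Further compounds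
F1 | step 8 | 1-[(1R,3S,4S)-4-methyl-3,4-bis(trimethylsilyloxy)cyclohexyl]ethan-1-one | CC(=O)[C@@H]1CC[C@](C)(O[Si](C)(C)C)[C@@H](O[Si](C)(C)C)C1
F2 | step 8 | 1-[(1R,3S,4S)-3-hydroxy-4-methyl-4-(trimethylsilyloxy)cyclohexyl]ethan-1-one | CC(=O)[C@@H]1CC[C@](C)(O[Si](C)(C)C)[C@@H](O)C1
F3 | step 8 | (1S,2S,5R)-5-acetyl-2-methyl-2-(trimethylsilyloxy)cyclohexyl trifluoromethanesulfonate | CC(=O)[C@@H]1CC[C@](C)(O[Si](C)(C)C)[C@@H](OS(=O)(=O)C(F)(F)F)C1
F4 | step 8 | 1-[(1R,3R,4S)-3-bromo-4-methyl-4-(trimethylsilyloxy)cyclohexyl]ethan-1-one | CC(=O)[C@@H]1CC[C@](C)(O[Si](C)(C)C)[C@H](Br)C1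
F5 | step 10 | 1-[(1R,3R,4S)-3-bromo-4-methyl-4-(trimethylsilyloxy)cyclohexyl]ethenyl trifluoromethanesulfonate | C=C(OS(=O)(=O)C(F)(F)F)[C@@H]1CC[C@](C)(O[Si](C)(C)C)[C@H](Br)C1
F6 | step 10 | trimethylsilyl ether of 21 at the tertiary hydroxyl | C=C(C[C@@H]1[C@@H](C(=C)C)CC[C@]2(C)O[C@H]12)[C@@H]1CC[C@](C)(O[Si](C)(C)C)[C@H](Br)C1
F7 | step 11 | chloro{[(1R,2R,3S,6S)-6-methyl-3-(prop-1-en-2-yl)-7-oxabicyclo[4.1.0]heptan-2-yl]methyl}zinc | Cl[Zn]C[C@@H]1[C@@H](C(=C)C)CC[C@]2(C)O[C@H]12
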